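## The problem

Target 25 is a 21-membered macrocycle in which two benzene rings are joined twice, once through a diaryl ether oxygen and once through an unbranched C14 chain, each ring being bridged meta. Ring A is a resorcinol (C1 OH, C3 chain, C5 ether oxygen). Ring B is a hydroquinone (C1 ether oxygen, C3 OH, C5 chain, C6 OH, with C6 lying between the ether carbon and the chain carbon). There is no stereocentre, so the task is one of connectivity and oxygen placement. The only stereo-elements met on the way (a racemic carbon in a pericyclic intermediate, the geometry of a metathesis alkene) are transient and are erased. Four aryl oxygens must be told apart: three end as free phenols and one as the ether. On ring A the ether oxygen is one of two otherwise equivalent resorcinol oxygens, which a late O-arylation could address only by desymmetrisation or protection. Ring B is a 2-aryloxy-6-alkylhydroquinone that air oxidises readily to the quinone, above all under base, so it should stay masked until the last step. The large ring has no conformational bias, so its closure needs high dilution and must tolerate a free phenol. The enabling feature is the 1-hydroxy-3-alkyl-5-aryloxy pattern of ring A. It is what forms when a 3-alkylcyclobutenone (C1 with its oxygen, C2, C3 with the chain, C4) takes up the two carbons of an aryloxyacetylene (C5 with the ether oxygen, C6), so ring A can be grown around an oxygen already bound to ring B.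

## Retrosynthesis

25 from 24. The two O–CH3 bonds on ring B are cut in the retrosynthetic sense, so the hydroquinone is carried as its dimethyl ether 24. Methyl is chosen over more labile groups because it must survive an organolithium base, palladium, ruthenium and prolonged heating. The forward step has to cleave two aryl methyl ethers, one of them flanked on both sides, without touching the diaryl ether.

24 from 23 from 22. The chain is cut at its central C–C bond, which is seen as the C=C of macrocyclic alkene 23 and then as the two terminal alkenes of diene 22. A central cut gives two identical oct-7-enyl arms that both come from bromide 1. A cut nearer a ring would need two different alkenyl reagents and a styrene or allylarene partner. The precursor is acyclic. The forward steps are a ring-closing metathesis that tolerates the free phenol, then saturation of the alkene.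

22 from 5 and 17. Ring A is taken apart at C1–C6 and C4–C5, giving cyclobutenone 5 (fragment 1) and aryl ethynyl ether 17 (fragment 2). The neighbouring cut, the ring A C5–O bond, would ask for mono-arylation of a 5-alkylresorcinol or a cross-coupling to a hindered phenol. The chosen cut makes the ether oxygen part of a reagent and gives the free C1 phenol without a protecting group. The precursors have one aromatic ring each. The forward reaction must be regioselective (aryloxy meta to the new hydroxyl) and must leave two terminal alkenes alone.

17 from 14 from 12 and 13. The triple bond is traced back to (E)-1,2-dichlorovinyl ether 14, and its O–C(sp2) bond is cut to phenol 12 and trichloroethylene 13. Trichloroethylene thereby supplies C5 and C6 of ring A. Other ynol ether syntheses pass through the same metal acetylide, and this one starts from the cheapest two-carbon unit. The forward steps need a phenoxide addition and a double elimination that spares the terminal alkene and the methyl ethers.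

12 from 10 and 1. The ring B C5–chain bond is cut as an aryl–alkyl cross-coupling between bromophenol 10 and zinc reagent 11, which is made from bromide 1. The alternative cut one bond further out (benzylic carbon to chain) is workable but costs two more steps and a second alkenyl bromide. The forward coupling must tolerate a free phenol and must not isomerise the primary alkyl group.

10 from 8 from 7 from 6. The ring B C1–O bond is traced to the formyl carbon of 8 (aryl migration to oxygen), the C6 methyl ether to the phenol of 7, and the C–Br bond to C–H of salicylaldehyde 6. Compound 6 already holds two of the three ring B oxygens in the right places. Its formyl group is a latent third oxygen, and its free hydroxyl directs bromine to the carbon that will carry the chain. The peracid step is placed before any alkene is present.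

5 from 2 and 1. The C3–chain bond of the cyclobutenone is cut to vinylogous ester 2 and Grignard reagent 3 (from 1), by carbonyl addition to give carbinol 4 and acid-mediated transposition. This is one operation from two purchasable compounds, and the four-membered ring is bought rather than built.

## Roads not taken

Alternative 1: Here the two phenolic C–O bonds at ring A C1 and ring B C3 are cut back to C–H, leading to the oxygen-free macrocycle A1. Forward, one-pot borylation (B2pin2, [Ir(OMe)(cod)]2, 4,4'-di-tert-butyl-2,2'-bipyridine) and oxidation (H2O2, NaOH) would give the symmetric diphenol A2.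
- Merits: A1 needs no protecting group and is simple to assemble. The two C–H bonds are related by symmetry, and each is the only position on its ring that is meta to both substituents, so steric control should give a single product. Up to A2 this road is shorter than the chosen one and makes its C–O bonds more economically.
- Weak point: A2 lacks the ring B C6 hydroxyl. That oxygen would have to go in afterwards, para to a phenol and between two substituents, on one of two identical rings. Nothing in the structure stops such an oxidation after one ring, so the outcome would be statistical.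
- Comparison: the chosen plan is longer, but ring B arrives with all three oxygens from 6 and ring A is built with exactly two, so the rings are never equivalent.

Alternative 2: Here ring A is carried at the cyclohexenone level and the ring A C5–O bond is cut, leading to the seco chloroenone A3. Forward, Cs2CO3 at high dilution lets the ring B phenoxide add to the 3-chlorocyclohexenone and expel chloride, giving the racemic macrocyclic vinylogous ester A4. Aromatisation and demethylation would follow.
- Merits: the C–O bond forms on an activated electrophile under mild base without copper. Ether formation and macrocyclisation are one step, which saves the separate metathesis and hydrogenation. The stereocentre of A4 is of no consequence.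
- Weak points: A3 needs a long linear build of a 5-substituted cyclohexane-1,3-dione tethered through fourteen carbons to ring B. Ring A must still be dehydrogenated to the phenol in the presence of the easily oxidised dimethoxyarene. A 21-membered ring closure by addition–elimination has no templating.
- Comparison: this road is better in the number of ring-forming operations. The chosen plan sets against it that ring A appears aromatic with its free phenol in one step, and that both fragments are short.

Alternative 3: Here ring B is cut at C3–C4, C5–C6 and C6–C1, leading to the tethered β-aryloxyvinyl(methoxy)carbene complex A5, which carries a (CO)5Cr unit and a terminal alkyne. Forward, heating at high dilution would insert the alkyne and one CO, closing ring B and the macrocycle together to give A6 (ring B C6 phenol free, C3 and ring A as methyl ethers).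
- Merits: three bonds and two rings form in one step, which makes this the most convergent road and better than the chosen plan in bonds made per step. The usual regiochemistry of terminal alkynes places the chain next to the new hydroxyl, as required.
- Weak points: it needs stoichiometric chromium. A5 holds a reactive carbene and its own alkyne partner in one molecule and must be made and handled without premature reaction. The arene–chromium product must be decomplexed oxidatively, and a hydroquinone monoether is prone to go on to the quinone at that stage.
- Comparison: the chosen plan accepts a separate macrocyclisation but builds its ring by a metal-free thermal cascade from two fragments that can each be purified and stored for a short time.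

Key step: step 8

Remark: the metathesis alkene of 23 is expected as an E/Z mixture, which is immaterial because step 10 saturates it, so 23 is drawn without alkene geometry. Compounds 1, 2, 6 and 13 are taken as purchasable.

## Steps

Step 1
Reactants: 1 8-bromooct-1-ene; 2 3-ethoxycyclobut-2-en-1-one
Product: 5 3-(oct-7-en-1-yl)cyclobut-2-en-1-one (fragment 1), via oct-7-enylmagnesium bromide 3 (not isolated), via 3-ethoxy-1-(oct-7-en-1-yl)cyclobut-2-en-1-ol 4 (not isolated)
Conditions: Mg, THF, 25 → 65 °C; then 2, THF, −78 → 0 °C; then 1 M HCl, 0 → 25 °C
Reagents that add atoms: water, O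
Why: Grignard 1,2-addition to the vinylogous ester gives carbinol 4 (as its magnesium alkoxide); aqueous acid hydrolyses the enol ether and eliminates water, transposing the carbonyl to the former ethoxy carbon, which is the standard entry to 3-alkylcyclobutenones. Enolisation of 2 is not expected to compete, since it would create a cyclobutadiene-like enolate.

Step 2
Reactants: 6 2-hydroxy-5-methoxybenzaldehyde
Product: 7 3-bromo-2-hydroxy-5-methoxybenzaldehyde
Conditions: Br2, NaOAc, AcOH, 25 °C
Reagents that add atoms: bromine, BrBr
Why: Electrophilic aromatic bromination; the free hydroxyl is the strongest director and its para position is occupied, so bromine should enter C3, ortho to OH, with NaOAc buffering the HBr.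

Step 3
Reactants: 7 3-bromo-2-hydroxy-5-methoxybenzaldehyde
Product: 8 3-bromo-2,5-dimethoxybenzaldehyde
Conditions: MeI, K2CO3, DMF, 25 °C
Reagents that add atoms: iodomethane, CI
Why: Williamson O-methylation of the phenoxide; the hydrogen-bonded, doubly flanked phenol still alkylates readily in DMF.

Step 4
Reactants: 8 3-bromo-2,5-dimethoxybenzaldehyde
Product: 10 3-bromo-2,5-dimethoxyphenol, via 3-bromo-2,5-dimethoxyphenyl formate 9 (not isolated)
Conditions: mCPBA, CH2Cl2, 25 °C; then K2CO3 (cat.), MeOH, 25 °C
Reagents that add atoms: mCPBA, OOC(=O)c1cccc(Cl)c1
Why: Baeyer–Villiger (Dakin-type) oxidation in which the ortho-methoxyaryl group migrates in preference to hydride, giving formate 9, which is methanolysed in the same flask. The peracid is used before any alkene is in the molecule.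

Step 5
Reactants: 10 3-bromo-2,5-dimethoxyphenol; 1 8-bromooct-1-ene
Product: 12 2,5-dimethoxy-3-(oct-7-en-1-yl)phenol, via oct-7-enylzinc bromide 11 (not isolated)
Conditions: 1, Zn, LiCl, THF, 50 °C; then 10, Pd(OAc)2 (2 mol %), SPhos (4 mol %), THF, 25 → 50 °C
Reagents that add atoms: none
Why: Negishi sp2–sp3 coupling with a primary alkylzinc halide made by LiCl-assisted zinc insertion. The Pd/SPhos system couples primary alkylzincs without chain isomerisation and is known to tolerate free phenols, because protonolysis of the C–Zn bond by ArOH is slow next to transmetalation.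

Step 6
Reactants: 12 2,5-dimethoxy-3-(oct-7-en-1-yl)phenol; 13 trichloroethylene
Product: 14 1-{[(E)-1,2-dichloroethenyl]oxy}-2,5-dimethoxy-3-(oct-7-en-1-yl)benzene
Conditions: K2CO3, DMF, 70 °C
Reagents that add atoms: none
Why: Base converts 13 into dichloroacetylene in the flask and the phenoxide adds to it in an anti sense to give the (E)-1,2-dichlorovinyl ether; this is the usual first stage of the trichloroethylene route to ynol ethers.

Step 7
Reactants: 14 1-{[(E)-1,2-dichloroethenyl]oxy}-2,5-dimethoxy-3-(oct-7-en-1-yl)benzene
Product: 17 1-(ethynyloxy)-2,5-dimethoxy-3-(oct-7-en-1-yl)benzene (fragment 2), via chloroethynyl ether 15 (not isolated), via lithium aryloxyacetylide 16 (not isolated)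
Conditions: n-BuLi (2.5 equiv), Et2O, −78 → −40 °C; then H2O, −78 → 0 °C
Reagents that add atoms: none
Why: Dehydrochlorination followed by chlorine–lithium exchange: n-BuLi removes the vinyl proton, LiCl is lost to give 15, a second equivalent exchanges the alkynyl chlorine to give 16, and cold protonation releases 17. Terminal aryl ethynyl ethers are known, isolable compounds; 17 is kept cold in solution and used at once.

Step 8
Reactants: 5 3-(oct-7-en-1-yl)cyclobut-2-en-1-one; 17 1-(ethynyloxy)-2,5-dimethoxy-3-(oct-7-en-1-yl)benzene
Product: 22 3-[2,5-dimethoxy-3-(oct-7-en-1-yl)phenoxy]-5-(oct-7-en-1-yl)phenol, via vinylketene 18 (not isolated), via cyclobutenone adduct 19 (not isolated), via dienylketene 20 (not isolated), via cyclohexadienone 21 (not isolated)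
Conditions: 5 (1.5 equiv), toluene, 80 → 110 °C, sealed tube; then KOH, MeOH, 25 °C
Reagents that add atoms: none
Why: Danheiser benzannulation, the known reaction of cyclobutenones with alkoxy- and siloxyacetylenes, applied here to an aryl ynol ether. Near 80 °C cyclobutenone 5 opens (4π, conrotatory) to vinylketene 18; the terminal carbon of 17, made nucleophilic by the aryloxy oxygen, attacks the ketene carbonyl carbon, and the [2+2] adduct 19 forms with the two C–C bonds that become ring A C1–C6 and C4–C5. Adduct 19 opens reversibly (4π) to dienylketene 20, and the isomer with the ketene and the 1,1-disubstituted alkene cis on the central double bond closes the six-membered ring A by thermal disrotatory 6π-electrocyclisation at C1–C2; dienone 21 then tautomerises irreversibly to phenol 22. The step needs regioselectivity (aryloxy meta to the new hydroxyl, chain at C3), which follows from the matched polarity of ketene and ynol ether. It also needs chemoselectivity for the ynol ether over two terminal alkenes, which is secured because unactivated monosubstituted alkenes do not add to vinylketenes at these temperatures. An aryl ynol ether has no O-alkyl hydrogen for retro-ene loss of an alkene, so it should survive the heating better than an alkyl ynol ether. No stereocentre remains: the one in 19 is racemic and is erased on ring opening. Excess ketene can acylate the product phenol, and the KOH/MeOH treatment returns any such ester to 22.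

Step 9
Reactants: 22 3-[2,5-dimethoxy-3-(oct-7-en-1-yl)phenoxy]-5-(oct-7-en-1-yl)phenol
Product: 23 1²,1⁵-dimethoxy-2-oxa-1,3(1,3)-dibenzenacycloheptadecaphan-10-en-3⁵-ol (E/Z mixture; ring B is locant 1 and ring A is locant 3)
Conditions: RuCl2(=CHPh)(PCy3)(H2IMes) (5 mol %), CH2Cl2 (1 mM), 40 °C
Reagents that add atoms: none
Why: Ring-closing olefin metathesis of two unhindered terminal alkenes, driven by loss of ethene. High dilution favours the 21-membered ring over oligomers, and the second-generation Grubbs catalyst tolerates the free phenol.

Step 10
Reactants: 23 1²,1⁵-dimethoxy-2-oxa-1,3(1,3)-dibenzenacycloheptadecaphan-10-en-3⁵-ol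
Product: 24 1²,1⁵-dimethoxy-2-oxa-1,3(1,3)-dibenzenacycloheptadecaphan-3⁵-ol
Conditions: H2 (1 atm), Pd/C, EtOAc, 25 °C
Reagents that add atoms: none
Why: Heterogeneous catalytic hydrogenation of a 1,2-disubstituted alkene; the aryl methyl ethers and the diaryl ether are inert under these conditions, and both alkene isomers converge on one product.

Step 11
Reactants: 24 1²,1⁵-dimethoxy-2-oxa-1,3(1,3)-dibenzenacycloheptadecaphan-3⁵-ol
Product: 25 2-oxa-1,3(1,3)-dibenzenacycloheptadecaphane-1²,1⁵,3⁵-triol (target)
Conditions: BBr3, CH2Cl2, −78 → 0 °C; then H2O
Reagents that add atoms: none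
Why: Lewis-acid cleavage of aryl methyl ethers by BBr3 (boron binds oxygen, bromide attacks the methyl carbon). The diaryl ether offers no alkyl carbon and should survive, and an acidic work-up under argon keeps the hydroquinone reduced.

## Compound list

1 | 8-bromooct-1-ene | BrCCCCCCC=C | starting material
2 | 3-ethoxycyclobut-2-en-1-one | CCOC1=CC(=O)C1 | starting material
3 | oct-7-enylmagnesium bromide | Br[Mg]CCCCCCC=C | intermediate
4 | rac-3-ethoxy-1-(oct-7-en-1-yl)cyclobut-2-en-1-ol (formed as its magnesium alkoxide) | CCOC1=CC(O)(CCCCCCC=C)C1 | intermediate
5 | 3-(oct-7-en-1-yl)cyclobut-2-en-1-one (fragment 1) | O=C1C=C(CCCCCCC=C)C1 | intermediate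
6 | 2-hydroxy-5-methoxybenzaldehyde | COc1ccc(O)c(C=O)c1 | starting material
7 | 3-bromo-2-hydroxy-5-methoxybenzaldehyde | COc1cc(Br)c(O)c(C=O)c1 | intermediate
8 | 3-bromo-2,5-dimethoxybenzaldehyde | COc1cc(Br)c(OC)c(C=O)c1 | intermediate
9 | 3-bromo-2,5-dimethoxyphenyl formate | COc1cc(Br)c(OC)c(OC=O)c1 | intermediate
10 | 3-bromo-2,5-dimethoxyphenol | COc1cc(O)c(OC)c(Br)c1 | intermediate
11 | oct-7-enylzinc bromide | Br[Zn]CCCCCCC=C | intermediate
12 | 2,5-dimethoxy-3-(oct-7-en-1-yl)phenol | COc1cc(O)c(OC)c(CCCCCCC=C)c1 | intermediate
13 | trichloroethylene | ClC=C(Cl)Cl | starting material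
14 | 1-{[(E)-1,2-dichloroethenyl]oxy}-2,5-dimethoxy-3-(oct-7-en-1-yl)benzene | Cl/C=C(/Cl)Oc1cc(OC)cc(CCCCCCC=C)c1OC | intermediate
15 | 1-[(chloroethynyl)oxy]-2,5-dimethoxy-3-(oct-7-en-1-yl)benzene | ClC#COc1cc(OC)cc(CCCCCCC=C)c1OC | intermediate
16 | lithium [2,5-dimethoxy-3-(oct-7-en-1-yl)phenoxy]ethynide | [Li]C#COc1cc(OC)cc(CCCCCCC=C)c1OC | intermediate
17 | 1-(ethynyloxy)-2,5-dimethoxy-3-(oct-7-en-1-yl)benzene (fragment 2) | C#COc1cc(OC)cc(CCCCCCC=C)c1OC | intermediate
18 | 3-methylideneundeca-1,10-dien-1-one (vinylketene) | O=C=CC(=C)CCCCCCC=C | intermediate
19 | rac-4-(deca-1,9-dien-2-yl)-3-[2,5-dimethoxy-3-(oct-7-en-1-yl)phenoxy]cyclobut-2-en-1-one | O=C1C=C(Oc2cc(OC)cc(CCCCCCC=C)c2OC)C1C(=C)CCCCCCC=C | intermediate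
20 | (3E)-3-[2,5-dimethoxy-3-(oct-7-en-1-yl)phenoxy]-5-methylidenetrideca-1,3,12-trien-1-one (dienylketene) | O=C=C/C(Oc1cc(OC)cc(CCCCCCC=C)c1OC)=C\C(=C)CCCCCCC=C | intermediate
21 | 3-[2,5-dimethoxy-3-(oct-7-en-1-yl)phenoxy]-5-(oct-7-en-1-yl)cyclohexa-2,4-dien-1-one | O=C1C=C(Oc2cc(OC)cc(CCCCCCC=C)c2OC)C=C(CCCCCCC=C)C1 | intermediate
22 | 3-[2,5-dimethoxy-3-(oct-7-en-1-yl)phenoxy]-5-(oct-7-en-1-yl)phenol | Oc1cc(CCCCCCC=C)cc(c1)Oc1cc(OC)cc(CCCCCCC=C)c1OC | intermediate
23 | 1²,1⁵-dimethoxy-2-oxa-1,3(1,3)-dibenzenacycloheptadecaphan-10-en-3⁵-ol (E/Z mixture) | Oc1cc2cc(c1)Oc1cc(OC)cc(c1OC)CCCCCCC=CCCCCCC2 | intermediate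
24 | 1²,1⁵-dimethoxy-2-oxa-1,3(1,3)-dibenzenacycloheptadecaphan-3⁵-ol | Oc1cc2cc(c1)Oc1cc(OC)cc(c1OC)CCCCCCCCCCCCCC2 | intermediate
25 | 2-oxa-1,3(1,3)-dibenzenacycloheptadecaphane-1²,1⁵,3⁵-triol | Oc1cc2cc(c1)Oc1cc(O)cc(c1O)CCCCCCCCCCCCCC2 | target

## Step count and risks

Total: 11 steps. Longest linear sequence: 10 steps (steps 2 to 11, from 6); fragment 1 is a one-step branch (step 1).

Step 8 (key step). The aryloxy oxygen donates less to the alkyne than an alkoxy or siloxy oxygen, so the [2+2] addition may be slow. The vinylketene could then dimerise, or the terminal ynol ether polymerise, before the two meet. Fallback, setting out from 12 and rejoining at 22, forms the ether by copper catalysis instead of building ring A: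
- Commercial 3,5-dibromophenol is protected (MOMCl, i-Pr2NEt, CH2Cl2) as 1,3-dibromo-5-(methoxymethoxy)benzene F1.
- One bromide is replaced by the chain with zinc reagent 11 under the conditions of step 5, F1 being in excess, to give 1-bromo-3-(methoxymethoxy)-5-(oct-7-en-1-yl)benzene F2.
- Ullmann coupling of F2 with phenol 12 (CuI, picolinic acid, K3PO4, DMSO, 90 °C) gives 1-[3-(methoxymethoxy)-5-(oct-7-en-1-yl)phenoxy]-2,5-dimethoxy-3-(oct-7-en-1-yl)benzene F3.
- HCl in MeOH removes the acetal and returns 22.

Step 7. Loss of the terminal ynol ether during isolation is the likely failure, by hydration to the aryl acetate on silica or by oligomerisation on concentration. Fallback, from 14 back to 17: acetylide 16 is generated as in step 7 and quenched with Me3SiCl instead of water. This gives trimethyl({[2,5-dimethoxy-3-(oct-7-en-1-yl)phenoxy]ethynyl})silane F4, a C-silylated ynol ether that should tolerate chromatography and storage. Bu4NF in THF at 0 °C then releases 17 in solution immediately before step 8.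

Step 5. The free phenol may protonate the alkylzinc faster than hoped, or the electron-rich phenoxide-bearing bromide may add oxidatively so slowly that reduction of the aryl bromide wins. Fallback, from 8 back to 12, makes the chain bond at the benzylic carbon and also bypasses step 4:
- NaBH4 in MeOH reduces 8 to (3-bromo-2,5-dimethoxyphenyl)methanol F5.
- PBr3 gives 1-bromo-3-(bromomethyl)-2,5-dimethoxybenzene F6.
- Hept-6-enylmagnesium bromide F7 (from commercial 7-bromohept-1-ene and Mg) couples at the benzylic carbon under Li2CuCl4 catalysis (THF, −20 °C) to give 1-bromo-2,5-dimethoxy-3-(oct-7-en-1-yl)benzene F8.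
- Bromine–lithium exchange (n-BuLi, THF, −78 °C) gives [2,5-dimethoxy-3-(oct-7-en-1-yl)phenyl]lithium F9.
- B(OMe)3 converts F9 into dimethyl [2,5-dimethoxy-3-(oct-7-en-1-yl)phenyl]boronate F10.
- H2O2/NaOH oxidises F10 to phenol 12.

Step 9. Two failures are likely: intermolecular metathesis to dimers and oligomers, since nothing preorganises the diene, and ruthenium hydride-mediated alkene migration before closure. Migration would give ring-contracted homologues that cannot be separated after hydrogenation. Fallback, from 22 back to 23: both terminal alkenes are cleaved (OsO4 cat., NaIO4, 2,6-lutidine, dioxane/H2O) to 7-{3-[3-hydroxy-5-(7-oxoheptyl)phenoxy]-2,5-dimethoxyphenyl}heptanal F11. Intramolecular McMurry coupling (TiCl3, Zn–Cu couple, DME, reflux, slow addition) then joins the two aldehyde carbons to give 23 with a chain length fixed by constitution.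

Step 11. Incomplete cleavage of one ether, or oxidation of the liberated hydroquinone during work-up, would give mixtures of phenol, monoether and quinone. Fallback, from 24 back to 25: oxidative demethylation with (NH4)2Ce(NO3)6 in MeCN/H2O at 0 °C takes the para-dimethoxyarene, the most easily oxidised ring, deliberately to the ring B para-quinone of 25, F12 (2-aryloxy-6-alkyl-1,4-benzoquinone macrocycle with the ring A phenol free). Na2S2O4 in EtOAc/H2O then reduces F12 to 25.

## Further compounds

F1 | step 8 | 1,3-dibromo-5-(methoxymethoxy)benzene | COCOc1cc(Br)cc(Br)c1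
F2 | step 8 | 1-bromo-3-(methoxymethoxy)-5-(oct-7-en-1-yl)benzene | COCOc1cc(Br)cc(CCCCCCC=C)c1
F3 | step 8 | 1-[3-(methoxymethoxy)-5-(oct-7-en-1-yl)phenoxy]-2,5-dimethoxy-3-(oct-7-en-1-yl)benzene | COCOc1cc(CCCCCCC=C)cc(c1)Oc1cc(OC)cc(CCCCCCC=C)c1OC
F4 | step 7 | trimethyl({[2,5-dimethoxy-3-(oct-7-en-1-yl)phenoxy]ethynyl})silane | C[Si](C)(C)C#COc1cc(OC)cc(CCCCCCC=C)c1OC
F5 | step 5 | (3-bromo-2,5-dimethoxyphenyl)methanol | COc1cc(Br)c(OC)c(CO)c1
F6 | step 5 | 1-bromo-3-(bromomethyl)-2,5-dimethoxybenzene | COc1cc(Br)c(OC)c(CBr)c1
F7 | step 5 | hept-6-enylmagnesium bromide | Br[Mg]CCCCCC=C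
F8 | step 5 | 1-bromo-2,5-dimethoxy-3-(oct-7-en-1-yl)benzene | COc1cc(Br)c(OC)c(CCCCCCC=C)c1
F9 | step 5 | [2,5-dimethoxy-3-(oct-7-en-1-yl)phenyl]lithium | [Li]c1cc(OC)cc(CCCCCCC=C)c1OC
F10 | step 5 | dimethyl [2,5-dimethoxy-3-(oct-7-en-1-yl)phenyl]boronate | COB(OC)c1cc(OC)cc(CCCCCCC=C)c1OC
F11 | step 9 | 7-{3-[3-hydroxy-5-(7-oxoheptyl)phenoxy]-2,5-dimethoxyphenyl}heptanal | Oc1cc(CCCCCCC=O)cc(c1)Oc1cc(OC)cc(CCCCCCC=O)c1OC
F12 | step 11 | ring B para-quinone of 25 (macrocyclic 2-aryloxy-6-alkyl-1,4-benzoquinone, ring A phenol free) | Oc1cc2cc(c1)OC1=CC(=O)C=C(C1=O)CCCCCCCCCCCCCC2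
A1 | alternative 1 | 2-oxa-1,3(1,3)-dibenzenacycloheptadecaphane | c1cc2cc(c1)Oc1cccc(c1)CCCCCCCCCCCCCC2
A2 | alternative 1 | 2-oxa-1,3(1,3)-dibenzenacycloheptadecaphane-1⁵,3⁵-diol | Oc1cc2cc(c1)Oc1cc(O)cc(c1)CCCCCCCCCCCCCC2
A3 | alternative 2 | rac-3-chloro-5-[14-(3-hydroxy-2,5-dimethoxyphenyl)tetradecyl]cyclohex-2-en-1-one | O=C1C=C(Cl)CC(C1)CCCCCCCCCCCCCCc1cc(OC)cc(O)c1OC
A4 | alternative 2 | racemic macrocyclic 3-aryloxycyclohex-2-en-1-one (ring A at the cyclohexenone level, ring B as dimethyl ether) | O=C1C=C2CC(C1)CCCCCCCCCCCCCCc1cc(OC)cc(O2)c1OC
A5 | alternative 3 | pentacarbonyl{(2E)-3-[3-(hexadec-15-yn-1-yl)-5-methoxyphenoxy]-1-methoxyprop-2-en-1-ylidene}chromium | COC(=[Cr](=C=O)(=C=O)(=C=O)(=C=O)=C=O)/C=C/Oc1cc(OC)cc(CCCCCCCCCCCCCCC#C)c1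
A6 | alternative 3 | 1⁵,3⁵-dimethoxy-2-oxa-1,3(1,3)-dibenzenacycloheptadecaphan-1²-ol | COc1cc2cc(c1)Oc1cc(OC)cc(c1O)CCCCCCCCCCCCCC2
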